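**Retrosynthetic overview**

- The plan rests on the contiguous ring carbons C2 (OH), C3 (OMe), C4 (Me) and C5 (OH). They are the four carbons of a squarate-derived cyclobutenone (C2 carbonyl, C5 carbinol), and C1 and C6 are a trans CH=CH unit attached to C5. Closing C1–C2 makes the benzene ring and puts the branched chain on C1, a position that substitution of a finished 2-methoxy-3-methylhydroquinone would not choose (it goes para to OMe, to C6).
- Target 27 ⇐ phenol 21: silylate the second phenol oxygen, free C8–OH selectively, acylate with angelic acid through a mixed anhydride, remove the aryl silyl groups with fluoride.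
- 21 ⇐ cyclobutenone 18 by thermal four-electron opening and six-electron closure. 18 ⇐ dimethyl squarate 12 by dienyllithium addition, O-silylation, then methyllithium and acid-induced carbonyl transposition, which fixes the order O, OMe, Me, O.
- Dienyllithium 13 ⇐ dienylstannane 11 ⇐ enol triflate 9 + (E)-1,2-bis(tributylstannyl)ethene (C1–C7 bond). 9 ⇐ methyl ketone 7 ⇐ methyl (S)-glycidate 1 + isobutenyl Grignard reagent 2 (C8 from the chiral pool, C9–C10 bond).
- Ring order: the four-membered ring is bought with the squarate; the benzene ring, the only ring built, is formed in step 10.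

Key step: step 10

Remark on numbering: ring C1 (side chain), C2 (OH), C3 (OMe), C4 (Me), C5 (OH), C6 (H); chain C7 (bearing methylene C14), C8 (ester carbinol, S), C9, C10, C11. "Dienyl" stands for the (1E,4S)-7-methyl-3-methylidene-4-[(triethylsilyl)oxy]octa-1,6-dien-1-yl group.

Assumption: methyl (S)-glycidate and a THF solution of (2-methylprop-1-en-1-yl)magnesium bromide are bought. The phosphonopropanoic acid used in one fallback is made by saponifying its commercial ethyl ester.

**Route**

Step 1
Reactants: 1 methyl (S)-glycidate; 2 (2-methylprop-1-en-1-yl)magnesium bromide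
Product: 3 methyl (2S)-2-hydroxy-5-methylhex-4-enoate
Conditions: CuI (10 mol %), THF, −78 to −40 °C; aq. NH4Cl
Reagents that add atoms: none
Why: Copper-catalysed SN2 opening of the terminal epoxide by the alkenyl Grignard reagent at the unsubstituted carbon is faster than attack on the ester at low temperature, and the stereocentre (future C8) is not touched, so the S configuration of the glycidate is carried over.

Step 2
Reactants: 3 methyl (2S)-2-hydroxy-5-methylhex-4-enoate
Product: 4 methyl (2S)-5-methyl-2-[(triethylsilyl)oxy]hex-4-enoate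
Conditions: Et3SiCl, imidazole, CH2Cl2, 0 °C to rt
Reagents that add atoms: chlorotriethylsilane, CC[Si](Cl)(CC)CC
Why: Imidazole-mediated silylation of a secondary alcohol, chosen so that this ether survives organolithium chemistry and can later be removed in the presence of aryl tert-butyldimethylsilyl ethers.

Step 3
Reactants: 4 methyl (2S)-5-methyl-2-[(triethylsilyl)oxy]hex-4-enoate
Product: 5 (2S)-N-methoxy-N,5-dimethyl-2-[(triethylsilyl)oxy]hex-4-enamide
Conditions: MeNHOMe·HCl, i-PrMgCl, THF, −20 to 0 °C
Reagents that add atoms: N,O-dimethylhydroxylamine hydrochloride, CNOC.Cl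
Why: Direct aminolysis of the ester by the chloromagnesium amide gives the Weinreb amide, and the weakly acidic α-silyloxy methine is not enolized at this temperature.

Step 4
Reactants: 5 (2S)-N-methoxy-N,5-dimethyl-2-[(triethylsilyl)oxy]hex-4-enamide
Product: 7 (3S)-6-methyl-3-[(triethylsilyl)oxy]hept-5-en-2-one, via magnesium-chelated tetrahedral adduct 6 (not isolated)
Conditions: MeMgBr, THF, 0 °C; aq. NH4Cl
Reagents that add atoms: methylmagnesium bromide, C[Mg]Br
Why: Weinreb ketone synthesis, in which the chelated adduct 6 persists until work-up so that the Grignard reagent adds only once.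

Step 5
Reactants: 7 (3S)-6-methyl-3-[(triethylsilyl)oxy]hept-5-en-2-one
Product: 9 (3S)-6-methyl-3-[(triethylsilyl)oxy]hepta-1,5-dien-2-yl trifluoromethanesulfonate, via potassium enolate 8 (not isolated)
Conditions: KN(SiMe3)2, THF, −78 °C; PhNTf2, −78 to 0 °C
Reagents that add atoms: N-phenylbis(trifluoromethanesulfonimide), O=S(=O)(N(c1ccccc1)S(=O)(=O)C(F)(F)F)C(F)(F)F
Why: Kinetic deprotonation by the bulky amide base takes a methyl proton and not the hindered methine beside the silyloxy group, and O-sulfonylation of the terminal enolate gives the 1,1-disubstituted alkenyl triflate (C7 with C14 in place) without touching C8.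

Step 6
Reactants: 9 (3S)-6-methyl-3-[(triethylsilyl)oxy]hepta-1,5-dien-2-yl trifluoromethanesulfonate; 10 (E)-1,2-bis(tributylstannyl)ethene
Product: 11 tributyl(dienyl)stannane
Conditions: Pd(PPh3)4 (5 mol %), LiCl, THF, 60 °C, 10 in threefold excess
Reagents that add atoms: none
Why: Chloride-assisted Stille coupling of the alkenyl triflate with one tin terminus of the distannane forms the C1–C7 bond with retention of the trans geometry, and the excess of 10 keeps the second tin terminus uncoupled.

Step 7
Reactants: 11 tributyl(dienyl)stannane; 12 dimethyl squarate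
Product: 14 4-dienyl-4-hydroxy-2,3-dimethoxycyclobut-2-en-1-one (both epimers at the ring carbinol), via dienyllithium 13 (not isolated)
Conditions: n-BuLi (0.95 equiv), THF, −78 °C; then cannulated into 12, THF, −78 °C; aq. NH4Cl at −78 °C
Reagents that add atoms: none
Why: Tin–lithium exchange gives the alkenyllithium with retention of the E geometry, and at −78 °C it adds once, in 1,2 fashion, to one of the two equivalent carbonyl groups of the squarate; the new ring centre forms as both epimers, which does not matter because it is lost in step 10.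

Step 8
Reactants: 14 4-dienyl-4-hydroxy-2,3-dimethoxycyclobut-2-en-1-one
Product: 15 4-[(tert-butyldimethylsilyl)oxy]-4-dienyl-2,3-dimethoxycyclobut-2-en-1-one
Conditions: TBSOTf, 2,6-lutidine, CH2Cl2, −78 to 0 °C
Reagents that add atoms: tert-butyldimethylsilyl trifluoromethanesulfonate, CC(C)(C)[Si](C)(C)OS(=O)(=O)C(F)(F)F
Why: A silyl triflate with a hindered pyridine base silylates the tertiary alcohol; masking this oxygen confines the ionization of step 9 to the other carbinol and later delivers C5–O already protected.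

Step 9
Reactants: 15 4-[(tert-butyldimethylsilyl)oxy]-4-dienyl-2,3-dimethoxycyclobut-2-en-1-one
Product: 18 4-[(tert-butyldimethylsilyl)oxy]-4-dienyl-2-methoxy-3-methylcyclobut-2-en-1-one (both epimers at the ring carbinol), via lithium alkoxide adduct 16 (not isolated), via tertiary trifluoroacetate 17 (not isolated)
Conditions: MeLi, THF, −78 °C; (CF3CO)2O, −78 °C; aq. NaHCO3
Reagents that add atoms: methyllithium, [Li]C; water, O
Why: Methyllithium adds 1,2 to the vinylogous ester carbonyl, only the new alkoxide is trifluoroacetylated, and ionization to the methoxy-stabilized cyclobutenyl cation followed by hydrolysis at the far methoxy-bearing carbon (a 1,3-carbonyl transposition of the Stork–Danheiser type, known for squarate adducts) places the carbonyl next to C–OMe and the methyl next to the silyloxy carbon.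

Step 10
Reactants: 18 4-[(tert-butyldimethylsilyl)oxy]-4-dienyl-2-methoxy-3-methylcyclobut-2-en-1-one
Product: 21 4-[(tert-butyldimethylsilyl)oxy]-2-methoxy-3-methyl-6-{(3S)-6-methyl-3-[(triethylsilyl)oxy]hepta-1,5-dien-2-yl}phenol, via dienylketene 19 (not isolated), via cyclohexa-2,4-dienone 20 (not isolated)
Conditions: toluene (degassed, 0.01 M), 110 °C
Reagents that add atoms: none
Why: Heating breaks the C2–C5 bond of the cyclobutenone by conrotatory four-electron electrocyclic opening, the silyloxy group on C5 turning outward so that the dienyl arm lies cis to the ketene in 19; a disrotatory six-electron electrocyclization then joins the ketene carbon C2 to C1, the far carbon of the trans CH=CH unit, and closes the six-membered carbocycle as dienone 20, whose enolization gives the aromatic ring irreversibly. The closest known reaction is the thermal ring expansion of 4-alkenyl-4-oxygenated cyclobutenones from squarate esters to hydroquinones and their mono-ethers (Moore rearrangement). The one ring formed is closed in the pericyclic 6π mode and no lasting stereocentre is made: the ring carbinol centre of 18 and the sp3 C1 of 20 both vanish on aromatization, and C8 lies outside the reacting array. The step needs torquoselectivity, which the outward preference of the oxygen donor on the breaking bond should provide, and six- over eight-electron closure, which the E geometry of C1=C6 should provide by holding C14 away from the ketene carbon; a ketene formed with the wrong sense of rotation can only reclose to 18, and with the oxygen silylated it cannot be trapped as a butenolide. The C7=C14 and C10=C11 alkenes and both silyl ethers are spectators under neutral thermal conditions, and high dilution disfavours Diels–Alder dimerization of the diene before it is consumed.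

Step 11
Reactants: 21 4-[(tert-butyldimethylsilyl)oxy]-2-methoxy-3-methyl-6-{(3S)-6-methyl-3-[(triethylsilyl)oxy]hepta-1,5-dien-2-yl}phenol
Product: 22 triethyl({(3S)-2-{2,5-bis[(tert-butyldimethylsilyl)oxy]-3-methoxy-4-methylphenyl}-6-methylhepta-1,5-dien-3-yl}oxy)silane
Conditions: TBSCl, imidazole, DMF, rt to 40 °C
Reagents that add atoms: tert-butyldimethylsilyl chloride, CC(C)(C)[Si](C)(C)Cl
Why: Imidazole-mediated silylation of the remaining phenol (C2–OH), so that only the C8 oxygen will be free for acylation.

Step 12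
Reactants: 22 triethyl({(3S)-2-{2,5-bis[(tert-butyldimethylsilyl)oxy]-3-methoxy-4-methylphenyl}-6-methylhepta-1,5-dien-3-yl}oxy)silane
Product: 23 (3S)-2-{2,5-bis[(tert-butyldimethylsilyl)oxy]-3-methoxy-4-methylphenyl}-6-methylhepta-1,5-dien-3-ol
Conditions: PPTS (10 mol %), MeOH/CH2Cl2, 0 °C
Reagents that add atoms: none
Why: Acid-catalysed methanolysis cleaves the secondary alkyl triethylsilyl ether much faster than aryl tert-butyldimethylsilyl ethers, which resist mild acid.

Step 13
Reactants: 23 (3S)-2-{2,5-bis[(tert-butyldimethylsilyl)oxy]-3-methoxy-4-methylphenyl}-6-methylhepta-1,5-dien-3-ol; 24 angelic acid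
Product: 26 (3S)-2-{2,5-bis[(tert-butyldimethylsilyl)oxy]-3-methoxy-4-methylphenyl}-6-methylhepta-1,5-dien-3-yl (2Z)-2-methylbut-2-enoate, via mixed anhydride 25 (not isolated)
Conditions: 2,4,6-Cl3C6H2COCl, Et3N, toluene, rt; then 23, toluene, 75 °C
Reagents that add atoms: none
Why: Yamaguchi esterification, in which the alcohol attacks the unshielded angeloyl carbonyl of the mixed anhydride; omitting a nucleophilic catalyst avoids the addition–elimination path that turns angelate into tiglate, and the C8–O bond is not broken, so the configuration is retained.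

Step 14
Reactants: 26 (3S)-2-{2,5-bis[(tert-butyldimethylsilyl)oxy]-3-methoxy-4-methylphenyl}-6-methylhepta-1,5-dien-3-yl (2Z)-2-methylbut-2-enoate
Product: 27 (3S)-2-(2,5-dihydroxy-3-methoxy-4-methylphenyl)-6-methylhepta-1,5-dien-3-yl (2Z)-2-methylbut-2-enoate
Conditions: Bu4NF, AcOH (1:1), THF, 0 °C, under argon
Reagents that add atoms: none
Why: Fluoride cleaves both aryl silyl ethers, and acetic acid keeps the phenols protonated so that acyl migration to the ortho phenol, ester cleavage and air oxidation of the hydroquinone are not promoted.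

**Compound list**

1 | methyl (2S)-oxirane-2-carboxylate (methyl (S)-glycidate) | COC(=O)[C@@H]1CO1 | starting material
2 | (2-methylprop-1-en-1-yl)magnesium bromide | CC(C)=C[Mg]Br | starting material
3 | methyl (2S)-2-hydroxy-5-methylhex-4-enoate | COC(=O)[C@H](CC=C(C)C)O | intermediate
4 | methyl (2S)-5-methyl-2-[(triethylsilyl)oxy]hex-4-enoate | COC(=O)[C@H](CC=C(C)C)O[Si](CC)(CC)CC | intermediate
5 | (2S)-N-methoxy-N,5-dimethyl-2-[(triethylsilyl)oxy]hex-4-enamide | CON(C)C(=O)[C@H](CC=C(C)C)O[Si](CC)(CC)CC | intermediate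
6 | bromomagnesium alkoxide of the tetrahedral adduct of MeMgBr and amide 5 | CC(O[Mg]Br)(N(C)OC)[C@H](CC=C(C)C)O[Si](CC)(CC)CC | intermediate
7 | (3S)-6-methyl-3-[(triethylsilyl)oxy]hept-5-en-2-one | CC(=O)[C@H](CC=C(C)C)O[Si](CC)(CC)CC | intermediate
8 | potassium (3S)-6-methyl-3-[(triethylsilyl)oxy]hepta-1,5-dien-2-olate | [K]OC(=C)[C@H](CC=C(C)C)O[Si](CC)(CC)CC | intermediate
9 | (3S)-6-methyl-3-[(triethylsilyl)oxy]hepta-1,5-dien-2-yl trifluoromethanesulfonate | C=C(OS(=O)(=O)C(F)(F)F)[C@H](CC=C(C)C)O[Si](CC)(CC)CC | intermediate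
10 | (E)-1,2-bis(tributylstannyl)ethene | CCCC[Sn](CCCC)(CCCC)/C=C/[Sn](CCCC)(CCCC)CCCC | starting material
11 | tributyl{(1E,4S)-7-methyl-3-methylidene-4-[(triethylsilyl)oxy]octa-1,6-dien-1-yl}stannane | CCCC[Sn](CCCC)(CCCC)/C=C/C(=C)[C@H](CC=C(C)C)O[Si](CC)(CC)CC | intermediate
12 | dimethyl squarate (3,4-dimethoxycyclobut-3-ene-1,2-dione) | COC1=C(OC)C(=O)C1=O | starting material
13 | {(1E,4S)-7-methyl-3-methylidene-4-[(triethylsilyl)oxy]octa-1,6-dien-1-yl}lithium | [Li]/C=C/C(=C)[C@H](CC=C(C)C)O[Si](CC)(CC)CC | intermediate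
14 | 4-hydroxy-2,3-dimethoxy-4-{(1E,4S)-7-methyl-3-methylidene-4-[(triethylsilyl)oxy]octa-1,6-dien-1-yl}cyclobut-2-en-1-one, both epimers at ring C4 | O=C1C(OC)=C(OC)C1(O)/C=C/C(=C)[C@H](CC=C(C)C)O[Si](CC)(CC)CC | intermediate
15 | 4-[(tert-butyldimethylsilyl)oxy]-2,3-dimethoxy-4-{(1E,4S)-7-methyl-3-methylidene-4-[(triethylsilyl)oxy]octa-1,6-dien-1-yl}cyclobut-2-en-1-one, both epimers at ring C4 | O=C1C(OC)=C(OC)C1(O[Si](C)(C)C(C)(C)C)/C=C/C(=C)[C@H](CC=C(C)C)O[Si](CC)(CC)CC | intermediate
16 | lithium 4-[(tert-butyldimethylsilyl)oxy]-2,3-dimethoxy-1-methyl-4-{(1E,4S)-7-methyl-3-methylidene-4-[(triethylsilyl)oxy]octa-1,6-dien-1-yl}cyclobut-2-en-1-olate | [Li]OC1(C)C(OC)=C(OC)C1(O[Si](C)(C)C(C)(C)C)/C=C/C(=C)[C@H](CC=C(C)C)O[Si](CC)(CC)CC | intermediate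
17 | 4-[(tert-butyldimethylsilyl)oxy]-2,3-dimethoxy-1-methyl-4-{(1E,4S)-7-methyl-3-methylidene-4-[(triethylsilyl)oxy]octa-1,6-dien-1-yl}cyclobut-2-en-1-yl trifluoroacetate | O=C(OC1(C)C(OC)=C(OC)C1(O[Si](C)(C)C(C)(C)C)/C=C/C(=C)[C@H](CC=C(C)C)O[Si](CC)(CC)CC)C(F)(F)F | intermediate
18 | 4-[(tert-butyldimethylsilyl)oxy]-2-methoxy-3-methyl-4-{(1E,4S)-7-methyl-3-methylidene-4-[(triethylsilyl)oxy]octa-1,6-dien-1-yl}cyclobut-2-en-1-one, both epimers at ring C4 | O=C1C(OC)=C(C)C1(O[Si](C)(C)C(C)(C)C)/C=C/C(=C)[C@H](CC=C(C)C)O[Si](CC)(CC)CC | intermediate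
19 | dienylketene from ring opening of 18, dienyl arm cis to the ketenyl group across the C4=C5 bond | O=C=C(OC)/C(C)=C(/O[Si](C)(C)C(C)(C)C)\C=C\C(=C)[C@H](CC=C(C)C)O[Si](CC)(CC)CC | intermediate
20 | 4-[(tert-butyldimethylsilyl)oxy]-2-methoxy-3-methyl-6-{(3S)-6-methyl-3-[(triethylsilyl)oxy]hepta-1,5-dien-2-yl}cyclohexa-2,4-dien-1-one | O=C1C(OC)=C(C)C(O[Si](C)(C)C(C)(C)C)=CC1C(=C)[C@H](CC=C(C)C)O[Si](CC)(CC)CC | intermediate
21 | 4-[(tert-butyldimethylsilyl)oxy]-2-methoxy-3-methyl-6-{(3S)-6-methyl-3-[(triethylsilyl)oxy]hepta-1,5-dien-2-yl}phenol | C=C(c1cc(O[Si](C)(C)C(C)(C)C)c(C)c(OC)c1O)[C@H](CC=C(C)C)O[Si](CC)(CC)CC | intermediate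
22 | triethyl({(3S)-2-{2,5-bis[(tert-butyldimethylsilyl)oxy]-3-methoxy-4-methylphenyl}-6-methylhepta-1,5-dien-3-yl}oxy)silane | C=C(c1cc(O[Si](C)(C)C(C)(C)C)c(C)c(OC)c1O[Si](C)(C)C(C)(C)C)[C@H](CC=C(C)C)O[Si](CC)(CC)CC | intermediate
23 | (3S)-2-{2,5-bis[(tert-butyldimethylsilyl)oxy]-3-methoxy-4-methylphenyl}-6-methylhepta-1,5-dien-3-ol | C=C(c1cc(O[Si](C)(C)C(C)(C)C)c(C)c(OC)c1O[Si](C)(C)C(C)(C)C)[C@H](CC=C(C)C)O | intermediate
24 | angelic acid, (2Z)-2-methylbut-2-enoic acid | C/C=C(/C)C(=O)O | starting material
25 | (2Z)-2-methylbut-2-enoic 2,4,6-trichlorobenzoic anhydride | C/C=C(/C)C(=O)OC(=O)c1c(Cl)cc(Cl)cc1Cl | intermediate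
26 | (3S)-2-{2,5-bis[(tert-butyldimethylsilyl)oxy]-3-methoxy-4-methylphenyl}-6-methylhepta-1,5-dien-3-yl (2Z)-2-methylbut-2-enoate | C=C(c1cc(O[Si](C)(C)C(C)(C)C)c(C)c(OC)c1O[Si](C)(C)C(C)(C)C)[C@H](CC=C(C)C)OC(=O)/C(C)=C\C | intermediate
27 | (3S)-2-(2,5-dihydroxy-3-methoxy-4-methylphenyl)-6-methylhepta-1,5-dien-3-yl (2Z)-2-methylbut-2-enoate | C=C(c1cc(O)c(C)c(OC)c1O)[C@H](CC=C(C)C)OC(=O)/C(C)=C\C | target

**Step count and risks**

Total: 14 steps. Longest linear sequence: 14 steps, from methyl (S)-glycidate 1 to target 27.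

The three steps most likely to fail:

Step 9, the carbonyl transposition. The ring may ionize on the wrong side, with loss of the silyloxy group from the dienyl-bearing carbon helped by the diene. The tertiary silyl ether may be cleaved by the trifluoroacetic acid set free, or methyllithium may add in conjugate fashion. The fallback sets out from dimethyl squarate 12 and dienyllithium 13 and comes back at cyclobutenone 18. It puts the methyl group in first and the dienyl group last, onto a carbonyl that is already in the right place, so no cation is generated on a dienyl-bearing ring. Squarate 12 with MeLi and then trifluoroacetic anhydride should give 3-methoxy-4-methylcyclobut-3-ene-1,2-dione F1. Its more electrophilic carbonyl, the one next to the methoxy-bearing carbon and outside the vinylogous ester, is converted to the dimethyl ketal with MeOSiMe3 and catalytic Me3SiOTf, giving 3,4,4-trimethoxy-2-methylcyclobut-2-en-1-one F2. Dienyllithium 13 adds to the one carbonyl left (THF, −78 °C) to give the tertiary cyclobutenol F3, which is silylated (TBSOTf, 2,6-lutidine) to the silyl ether F4. Mild aqueous acid (oxalic acid on wet silica gel, CH2Cl2) should hydrolyse the ketal and give 18.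

Step 6, the mono-coupling of the distannane. The product may couple a second time at its remaining tin terminus to give a symmetrical triene, transmetalation may be slow, and the dienylstannane may lose tin by protonolysis during purification. The fallback sets out from triflate 9 and comes back at dienyllithium 13. It brings the two-carbon unit in as an alkyne and installs the metal afterwards. Sonogashira coupling of 9 with trimethylsilylacetylene (Pd(PPh3)4, CuI, i-Pr2NH, THF) should give the silylated enyne F5. K2CO3 in methanol gives the terminal enyne F6. Hydrozirconation with Cp2Zr(H)Cl followed by I2 gives the (E)-dienyl iodide F7. Iodine–lithium exchange with t-BuLi (two equivalents, Et2O, −78 °C) gives 13, which is used as in step 7.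

Step 13, the angelate esterification. Acylation of the hindered allylic alcohol beside the ortho-silyloxy aryl group may be slow, and the angeloyl unit may isomerize from Z to E (tiglate) during the heating needed. The fallback sets out from alcohol 23 and comes back at ester 26. It builds the Z alkene on the ester instead of transferring it. Alcohol 23 is acylated with 2-[bis(2,2,2-trifluoroethoxy)phosphoryl]propanoic acid (DCC, DMAP, CH2Cl2) to the phosphonate ester F8. Still–Gennari olefination with acetaldehyde (KN(SiMe3)2, 18-crown-6, THF, −78 °C) should then give the (Z)-2-methylbut-2-enoate 26.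

**Further compounds**

F1 | step 9 | 3-methoxy-4-methylcyclobut-3-ene-1,2-dione | COC1=C(C)C(=O)C1=O
F2 | step 9 | 3,4,4-trimethoxy-2-methylcyclobut-2-en-1-one | O=C1C(C)=C(OC)C1(OC)OC
F3 | step 9 | 3,4,4-trimethoxy-2-methyl-1-{(1E,4S)-7-methyl-3-methylidene-4-[(triethylsilyl)oxy]octa-1,6-dien-1-yl}cyclobut-2-en-1-ol | OC1(/C=C/C(=C)[C@H](CC=C(C)C)O[Si](CC)(CC)CC)C(C)=C(OC)C1(OC)OC
F4 | step 9 | tert-butyldimethylsilyl ether of F3 | CC(C)(C)[Si](C)(C)OC1(/C=C/C(=C)[C@H](CC=C(C)C)O[Si](CC)(CC)CC)C(C)=C(OC)C1(OC)OC
F5 | step 6 | triethyl({(3S)-6-methyl-2-[(trimethylsilyl)ethynyl]hepta-1,5-dien-3-yl}oxy)silane | C=C(C#C[Si](C)(C)C)[C@H](CC=C(C)C)O[Si](CC)(CC)CC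
F6 | step 6 | triethyl{[(3S)-2-ethynyl-6-methylhepta-1,5-dien-3-yl]oxy}silane | C=C(C#C)[C@H](CC=C(C)C)O[Si](CC)(CC)CC
F7 | step 6 | triethyl{[(1E,4S)-1-iodo-7-methyl-3-methylideneocta-1,6-dien-4-yl]oxy}silane | I/C=C/C(=C)[C@H](CC=C(C)C)O[Si](CC)(CC)CC
F8 | step 13 | (3S)-2-{2,5-bis[(tert-butyldimethylsilyl)oxy]-3-methoxy-4-methylphenyl}-6-methylhepta-1,5-dien-3-yl 2-[bis(2,2,2-trifluoroethoxy)phosphoryl]propanoate | C=C(c1cc(O[Si](C)(C)C(C)(C)C)c(C)c(OC)c1O[Si](C)(C)C(C)(C)C)[C@H](CC=C(C)C)OC(=O)C(C)P(=O)(OCC(F)(F)F)OCC(F)(F)F
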